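The 2,5-dihydroxy-1,4-benzoquinone ring (C1=O, C2–OH, C3–CH3, C4=O, C5–OH, C6–chain) is read as two enolised α-keto-acyl halves, C1–C2–C3 and C4–C5–C6, joined head to tail. The key step forms the ring bonds C1–C6 and C3–C4 in one pot by a crossed Claisen–Dieckmann cascade: the sodium enolate of a 2-alkyl-3-oxosuccinate that already carries the complete (E)-nonadec-14-enyl chain is acylated by methyl 2-oxobutanoate, and the adduct closes the six-membered ring. A tert-butyl ester on the future C6 serves as temporary activating group and is removed by acidolysis and decarboxylation. The (E)-alkene comes from a stereoretentive alkyl–alkenyl Suzuki coupling.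

Key step: step 4

Assumption: 15-bromopentadecanoic acid (1) is taken as a catalogue starting material; the hydroxyquinone tautomers are one compound, drawn as in the target SMILES.

Step 1
Reactants: 1 15-bromopentadecanoic acid
Product: 2 tert-butyl 15-bromopentadecanoate
Conditions: tert-butyl 2,2,2-trichloroacetimidate (2 equiv), BF3·OEt2 (5 mol %), CH2Cl2/cyclohexane, rt
Reagents that add atoms: tert-butyl 2,2,2-trichloroacetimidate, CC(C)(C)OC(=N)C(Cl)(Cl)Cl
Why: Acid-catalysed O-tert-butylation of the carboxylic acid by the imidate (tert-butyl cation transfer) leaves the primary bromide untouched and installs an ester that is inert to KOt-Bu in step 2 and to acyl attack in step 4.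

Step 2
Reactants: 2 tert-butyl 15-bromopentadecanoate; 3 (E)-hex-1-en-1-ylboronic acid
Product: 4 tert-butyl (16E)-henicos-16-enoate
Conditions: Pd(OAc)2 (5 mol %), P(t-Bu)2Me·HBF4 (10 mol %), KOt-Bu (3 equiv), tert-amyl alcohol, rt
Reagents that add atoms: none
Why: Suzuki–Miyaura coupling of an unactivated primary alkyl bromide with an alkenylboronic acid, in which the bulky electron-rich trialkylphosphine on zerovalent palladium lets coupling outrun β-hydride elimination and the E geometry of 3 is carried over with retention.

Step 3
Reactants: 4 tert-butyl (16E)-henicos-16-enoate; 5 dimethyl oxalate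
Product: 7 1-tert-butyl 4-methyl 2-[(14E)-nonadec-14-en-1-yl]-3-oxobutanedioate, via lithium enolate 6 (not isolated)
Conditions: LiN(i-Pr)2 (1.1 equiv), THF, −78 °C; then transfer into dimethyl oxalate (1.5 equiv), THF, −78 °C; 1 M HCl quench, −78 to 0 °C
Reagents that add atoms: none
Why: Crossed Claisen condensation of a tert-butyl ester enolate with non-enolisable dimethyl oxalate, in which the chelated tetrahedral adduct should persist at −78 °C until the acidic quench, so that single acylation is expected; the new stereocentre forms racemic, is enolisable and vanishes in step 4.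

Step 4
Reactants: 7 1-tert-butyl 4-methyl 2-[(14E)-nonadec-14-en-1-yl]-3-oxobutanedioate; 8 methyl 2-oxobutanoate
Product: 12 2,5-dihydroxy-3-methyl-6-[(14E)-nonadec-14-en-1-yl]cyclohexa-2,5-diene-1,4-dione, via sodium enolate 9 (not isolated), via open-chain Claisen adduct 10 (not isolated), via cyclised tert-butyl ester 11 (not isolated)
Conditions: NaH (1.3 equiv), THF, 0 °C; 8 (2.5 equiv, slow addition), 0 to 40 °C; 1 M HCl work-up; then TFA, CH2Cl2, 0 °C to rt
Reagents that add atoms: none
Why: Proposed new method: sodium enolate 9 is C-acylated at its tertiary carbon by the ester carbonyl of 8 (crossed Claisen, new C1–C6 bond) to give 10, whose only enolisable position, the CH2 next to the diketone, is deprotonated by the liberated methoxide and attacks the methyl oxalyl ester (Dieckmann, new C3–C4 bond) to give the enolate of 11, and TFA then cleaves the tert-butyl ester so that the β-keto acid decarboxylates to 12. The closest known reaction type is the alkali-promoted head-to-tail self-condensation of two α-oxalyl esters to a 3,6-dialkyl-2,5-dihydroxy-1,4-benzoquinone, a double Claisen ring closure that is here run crossed between one α-oxalyl ester and one simple α-keto ester. The ring closes in the favoured 6-(enolendo)-exo-trig mode, whereas closure onto the neighbouring ketone or onto the tert-butyl ester would be 5-(enolendo)-exo-trig and disfavoured, and no stereocentre is set because the quaternary carbon of 10 and 11 is racemic and becomes sp2 on decarboxylation. Cross- over homo-condensation is needed and is secured by acidity: only 7 is a strong C–H acid, so NaH turns it completely into the donor 9, which as an anion cannot act as acceptor, while 8 stays neutral, is added slowly and is the only acceptor. Claisen over aldol reactivity is needed too: addition of 9 to the ketone of 8 is reversible and has no sink because the donor carbon becomes quaternary, whereas deprotonation of 11 to a vinylogous carboxylate makes the six-membered closure irreversible. The tert-butyl ester is too hindered to serve as acyl acceptor and later leaves as 2-methylpropene and CO2 without base.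

Compound list
1 | 15-bromopentadecanoic acid | OC(=O)CCCCCCCCCCCCCCBr | starting material
2 | tert-butyl 15-bromopentadecanoate | CC(C)(C)OC(=O)CCCCCCCCCCCCCCBr | intermediate
3 | (E)-hex-1-en-1-ylboronic acid | CCCC/C=C/B(O)O | starting material
4 | tert-butyl (16E)-henicos-16-enoate | CC(C)(C)OC(=O)CCCCCCCCCCCCCC/C=C/CCCC | intermediate
5 | dimethyl oxalate | COC(=O)C(=O)OC | starting material
6 | lithium enolate of 4 (enolate geometry not defined, not isolated) | [Li+].[O-]C(OC(C)(C)C)=CCCCCCCCCCCCCC/C=C/CCCC | intermediate
7 | 1-tert-butyl 4-methyl 2-[(14E)-nonadec-14-en-1-yl]-3-oxobutanedioate (racemic, keto form drawn) | COC(=O)C(=O)C(CCCCCCCCCCCCC/C=C/CCCC)C(=O)OC(C)(C)C | intermediate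
8 | methyl 2-oxobutanoate | CCC(=O)C(=O)OC | starting material
9 | sodium enolate of 7 (enolate geometry not defined, not isolated) | [Na+].[O-]C(C(=O)OC)=C(CCCCCCCCCCCCC/C=C/CCCC)C(=O)OC(C)(C)C | intermediate
10 | tert-butyl 2-(2-methoxy-2-oxoacetyl)-2-[(14E)-nonadec-14-en-1-yl]-3,4-dioxohexanoate (racemic, not isolated) | COC(=O)C(=O)C(CCCCCCCCCCCCC/C=C/CCCC)(C(=O)OC(C)(C)C)C(=O)C(=O)CC | intermediate
11 | tert-butyl 3-hydroxy-4-methyl-1-[(14E)-nonadec-14-en-1-yl]-2,5,6-trioxocyclohex-3-ene-1-carboxylate (racemic, one enol tautomer drawn, not isolated) | CC1=C(O)C(=O)C(CCCCCCCCCCCCC/C=C/CCCC)(C(=O)OC(C)(C)C)C(=O)C1=O | intermediate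
12 | 2,5-dihydroxy-3-methyl-6-[(14E)-nonadec-14-en-1-yl]cyclohexa-2,5-diene-1,4-dione | CCCC/C=C/CCCCCCCCCCCCCC1=C(O)C(=O)C(C)=C(O)C1=O | target

Total step count: 4. Longest linear sequence: 4 steps (1 → 2 → 4 → 7 → 12).

Steps most likely to fail

1. Step 4 (bears the new-method label). The crossed Claisen may be outrun by self-condensation of the acceptor, or the open-chain adduct may revert by retro-Claisen cleavage faster than it cyclises, so that formation of the ring enolate never becomes the sink. The fallback uses known chemistry and gives up role differentiation for the classical protocol in which both halves are α-oxalyl esters. It sets out from 7, which is condensed with an excess of commercial diethyl 2-methyl-3-oxosuccinate (CCOC(=O)C(=O)C(C)C(=O)OCC) under NaOEt in EtOH/THF. This is the long-known alkali-promoted head-to-tail self-condensation of α-oxalyl esters to 3,6-dialkyl-2,5-dihydroxy-1,4-benzoquinones, run as a mixed condensation. It should give, besides the small polar homodimer of the cheap partner, 1-tert-butyl 4-ethyl 4-methyl-1-[(14E)-nonadec-14-en-1-yl]-2,3,5,6-tetraoxocyclohexane-1,4-dicarboxylate F1. Ethoxide then cleaves the ethoxycarbonyl group of F1 as diethyl carbonate, which brings the sequence back to the route at 11, and TFA as in step 4 leads to 12. Cross-selectivity is then only statistical and rests on the excess of the cheap partner and on the easy removal of its homodimer.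

2. Step 3. Proton transfer from the acidic product to unreacted enolate, or a second enolate addition to the new ketone, may stall or over-run the oxalylation. The fallback replaces the anionic Claisen by an irreversible acylation of a neutral enol derivative. It sets out from 4, whose lithium enolate is trapped with Me3SiCl to give [(16E)-1-tert-butoxyhenicosa-1,16-dien-1-yl]oxy(trimethyl)silane F2. F2 is then C-acylated with methyl chlorooxoacetate (COC(=O)C(Cl)=O) in CH2Cl2, with catalytic ZnCl2 if needed, and the sequence comes back to the route at 7.

3. Step 2. β-Hydride elimination from the alkylpalladium intermediate, base-induced dehydrobromination of 2 or protodeboronation of 3 may erode the coupling. The fallback sets the E-alkene by alkyne reduction instead of stereoretentive coupling. It sets out from 1, which is alkylated with excess lithium hex-1-ynide (from hex-1-yne, CCCCC#C, and n-BuLi) in THF/DMPU to give henicos-16-ynoic acid F3. Dissolving-metal reduction of F3 with Li in liquid NH3 (anti addition) should give (16E)-henicos-16-enoic acid F4. F4 is tert-butylated under the conditions of step 1, and the sequence comes back to the route at 4.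

Further compounds
F1 | step 4 | 1-tert-butyl 4-ethyl 4-methyl-1-[(14E)-nonadec-14-en-1-yl]-2,3,5,6-tetraoxocyclohexane-1,4-dicarboxylate (mixture of diastereomers) | CCOC(=O)C1(C)C(=O)C(=O)C(CCCCCCCCCCCCC/C=C/CCCC)(C(=O)OC(C)(C)C)C(=O)C1=O
F2 | step 3 | [(16E)-1-tert-butoxyhenicosa-1,16-dien-1-yl]oxy(trimethyl)silane (ketene acetal geometry not defined) | CCCC/C=C/CCCCCCCCCCCCCC=C(O[Si](C)(C)C)OC(C)(C)C
F3 | step 2 | henicos-16-ynoic acid | CCCCC#CCCCCCCCCCCCCCCC(=O)O
F4 | step 2 | (16E)-henicos-16-enoic acid | CCCC/C=C/CCCCCCCCCCCCCCC(=O)O
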